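**Plan**

- Retrosynthesis: the MOM group on O7 is removed last. Ring C is then cut at C2–C3 and at O1–C8a in one operation, giving a chromane aldehyde (ring B with its fused dimethylpyran ring) and a 2-fluoroaryl methyl ketone, used as its enol silane (ring A). Behind these lie the two aryl–prenyl bonds and the aryl–acetyl bond.
- Enabling feature: in ring C the C4 carbonyl sits on C4a, ortho to C8a of ring A. The same carbonyl makes C3 a carbon nucleophile (as the enol silane) and makes C8a open to ipso attack once it carries fluorine. CH2=C(OSiMe3)–C4a=C8a–F is thus a benzo-fused 1-alkoxy-3-silyloxydiene, and the aldehyde C=O is its two-atom partner (formal [4+2]).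
- Forward, ring B piece: bromination and Stille prenylation of 2,2-dimethylchromane-6-carbaldehyde. Ring A piece: MOM ether of 4-bromo-3-fluorophenol, metalation between F and OMOM with prenylation, bromine-to-acetyl exchange, enol silane.
- Ring order: ring A, ring B and the dimethylpyran ring are carried intact; ring C is the only ring made and closes in the key step. Fluorine and the silyl group leave there as Me3SiF, and MOM is removed at the end.
- Stereochemistry: C2 is the only stereocentre. It is set as the (S)-carbinol in the catalyst-controlled aldol stage (Si-face attack) and kept in the ring closure, because the C2–O bond is not broken; no basic step follows.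

Key step: step 7

Assumption: the boron catalyst built from N-tosyl-(R)-tryptophan is taken to direct the enol silane to the Si face of the aldehyde; should a trial with the aldehyde partner show the opposite sense, the catalyst from N-tosyl-(S)-tryptophan takes its place and nothing else changes.

**Route**

Step 1
Reactants: 1 2,2-dimethylchromane-6-carbaldehyde
Product: 2 8-bromo-2,2-dimethylchromane-6-carbaldehyde
Conditions: Br2 (1.1 equiv), NaOAc, AcOH, rt, dark
Reagents that add atoms: bromine, BrBr
Why: Electrophilic aromatic bromination, in which the ring oxygen directs ortho and para, the para position carries the formyl group and C5 and C7 are deactivated by it, so that bromine should enter only at C8.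

Step 2
Reactants: 2 8-bromo-2,2-dimethylchromane-6-carbaldehyde
Product: 3 2,2-dimethyl-8-(3-methylbut-2-en-1-yl)chromane-6-carbaldehyde
Conditions: tributyl(3-methylbut-2-en-1-yl)stannane (1.3 equiv), Pd(PPh3)4 (5 mol %), DMF, 90 °C
Reagents that add atoms: tributyl(3-methylbut-2-en-1-yl)stannane, CC(C)=CC[Sn](CCCC)(CCCC)CCCC
Why: Stille cross-coupling of the aryl bromide with the allylic stannane, which should transfer the unbranched 3-methylbut-2-enyl group from its tin-bearing carbon and tolerates the free aldehyde.

Step 3
Reactants: 4 4-bromo-3-fluorophenol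
Product: 5 1-bromo-2-fluoro-4-(methoxymethoxy)benzene
Conditions: MOMCl (1.3 equiv), i-Pr2NEt (1.5 equiv), CH2Cl2, 0 °C to rt
Reagents that add atoms: chloromethyl methyl ether, COCCl
Why: Williamson-type O-alkylation to the methoxymethyl ether, which directs the coming metalation, survives amide bases, organolithiums and fluoride, and places the O7 donor meta to the carbon that is later substituted.

Step 4
Reactants: 5 1-bromo-2-fluoro-4-(methoxymethoxy)benzene
Product: 7 1-bromo-2-fluoro-4-(methoxymethoxy)-3-(3-methylbut-2-en-1-yl)benzene, via aryllithium 6 (not isolated)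
Conditions: LiN(i-Pr)2 (1.1 equiv), THF, −78 °C; CuBr·SMe2 (0.2 equiv), 1-bromo-3-methylbut-2-ene (1.3 equiv), −78 to −20 °C
Reagents that add atoms: 1-bromo-3-methylbut-2-ene, CC(C)=CCBr
Why: Directed ortho-metalation, in which the proton flanked by fluorine and the methoxymethoxy group is the most acidic and is removed by the amide base without bromine–lithium exchange, followed by copper-catalysed SN2 alkylation of the cold aryl metal at the primary carbon of the allylic bromide.

Step 5
Reactants: 7 1-bromo-2-fluoro-4-(methoxymethoxy)-3-(3-methylbut-2-en-1-yl)benzene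
Product: 10 1-[2-fluoro-4-(methoxymethoxy)-3-(3-methylbut-2-en-1-yl)phenyl]ethan-1-one, via aryllithium 8 (not isolated), via lithium hemiaminal adduct 9 (not isolated)
Conditions: n-BuLi (1.05 equiv), THF, −78 °C; N-methoxy-N-methylacetamide (1.5 equiv), −78 to −20 °C; aq. NH4Cl
Reagents that add atoms: N-methoxy-N-methylacetamide, CC(=O)N(C)OC
Why: Bromine–lithium exchange at −78 °C (cold enough to keep LiF on the ortho-fluoroaryllithium) followed by the Weinreb ketone synthesis, in which the chelated tetrahedral adduct 9 holds until work-up so that the aryllithium adds only once.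

Step 6
Reactants: 10 1-[2-fluoro-4-(methoxymethoxy)-3-(3-methylbut-2-en-1-yl)phenyl]ethan-1-one
Product: 12 ({1-[2-fluoro-4-(methoxymethoxy)-3-(3-methylbut-2-en-1-yl)phenyl]ethenyl}oxy)trimethylsilane, via lithium enolate 11 (not isolated)
Conditions: LiN(SiMe3)2 (1.1 equiv), THF, −78 °C; Me3SiCl (1.3 equiv), −78 to 0 °C; pentane, filtration under argon
Reagents that add atoms: chlorotrimethylsilane, C[Si](C)(C)Cl
Why: Kinetic enolisation and O-silylation (silyl enol ether formation) of a ketone whose only α-hydrogens are on the methyl group, so that a single enol silane should result.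

Step 7
Reactants: 12 ({1-[2-fluoro-4-(methoxymethoxy)-3-(3-methylbut-2-en-1-yl)phenyl]ethenyl}oxy)trimethylsilane; 3 2,2-dimethyl-8-(3-methylbut-2-en-1-yl)chromane-6-carbaldehyde
Product: 14 (2S)-2-[2,2-dimethyl-8-(3-methylbut-2-en-1-yl)chroman-6-yl]-7-(methoxymethoxy)-8-(3-methylbut-2-en-1-yl)chroman-4-one, via silyl aldol ether 13 (not isolated)
Conditions: 12 (1.2 equiv), (4R)-2-butyl-4-(1H-indol-3-ylmethyl)-3-tosyl-1,3,2-oxazaborolidin-5-one (20 mol %, from N-tosyl-(R)-tryptophan and n-BuB(OH)2), EtCN, −78 °C; then, in the same flask, n-Bu4N[Ph3SiF2] (20 mol %), THF, −78 to −20 °C; AcOH quench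
Reagents that add atoms: none
Why: Proposed new method: the boron Lewis acid binds the aldehyde oxygen of 3 and the terminal carbon of enol silane 12 (the future C3) adds through an open Mukaiyama transition state with silyl transfer to give 13; catalytic fluoride then frees the C2 alkoxide, which attacks C8a ipso to fluorine, passes through a Meisenheimer anion stabilised by the C4 carbonyl on C4a and expels fluoride, which desilylates the next molecule of 13, so that Me3SiF is the only by-product. The closest known reaction types are the enantioselective Mukaiyama aldol addition of aryl methyl ketone enol silanes with this class of boron catalyst, together with its aldol–cyclisation extension from 1-methoxy-3-silyloxybutadiene to 2-substituted 2,3-dihydropyran-4-ones, and the fluoride-catalysed SNAr etherification of activated aryl fluorides by silyl ethers; their union in one flask on an ortho-fluoroaryl enol silane has not been shown. Ring C closes by an intramolecular addition–elimination in which O1 attacks the trigonal carbon C8a while the departing C8a–F bond lies outside the new six-membered ring (6-exo closure), and since the C2–O bond is never broken the carbinol configuration is carried into the ring with retention. C2, the only new stereocentre, is set in the aldol stage by the catalyst, whose indole unit is taken to cover the Re face of the bound aldehyde so that C3 arrives at the Si face and gives the (S)-carbinol. The step needs ring closure to outrun retro-aldol cleavage and E1cB dehydration of the freed β-alkoxide: the closure is unimolecular through a six-membered transition state, the fragmentation is the entropically favoured path and is held back by working cold with only a small standing amount of alkoxide, and the O7 MOM ether is meta to C8a and so does not cancel the activation by the carbonyl. Site selectivity is secured because fluorine on C8a is the only nucleofuge ortho to the carbonyl, and stereochemical leakage is avoided because aldehyde 3 is consumed before fluoride is added, so that the small excess of 12 cannot form racemic aldolate.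

Step 8
Reactants: 14 (2S)-2-[2,2-dimethyl-8-(3-methylbut-2-en-1-yl)chroman-6-yl]-7-(methoxymethoxy)-8-(3-methylbut-2-en-1-yl)chroman-4-one
Product: 15 (2S)-2-[2,2-dimethyl-8-(3-methylbut-2-en-1-yl)chroman-6-yl]-7-hydroxy-8-(3-methylbut-2-en-1-yl)chroman-4-one
Conditions: 3 M aq. HCl, MeOH, 50 °C, stopped at full conversion
Reagents that add atoms: none
Why: Acid-catalysed acetal cleavage (transacetalisation to methanol) of the aryl MOM ether, routine for prenylated flavanones, which should leave C2 untouched because ring opening of a flavanone needs base, the time being kept short so that O7–H does not add across the C8 prenyl double bond.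

**Compound list**

1 | 2,2-dimethylchromane-6-carbaldehyde | CC1(C)CCc2cc(C=O)ccc2O1 | starting material
2 | 8-bromo-2,2-dimethylchromane-6-carbaldehyde | CC1(C)CCc2cc(C=O)cc(Br)c2O1 | intermediate
3 | 2,2-dimethyl-8-(3-methylbut-2-en-1-yl)chromane-6-carbaldehyde | CC(C)=CCc1cc(C=O)cc2c1OC(C)(C)CC2 | intermediate
4 | 4-bromo-3-fluorophenol | Oc1ccc(Br)c(F)c1 | starting material
5 | 1-bromo-2-fluoro-4-(methoxymethoxy)benzene | COCOc1ccc(Br)c(F)c1 | intermediate
6 | [3-bromo-2-fluoro-6-(methoxymethoxy)phenyl]lithium (not isolated) | COCOc1ccc(Br)c(F)c1[Li] | intermediate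
7 | 1-bromo-2-fluoro-4-(methoxymethoxy)-3-(3-methylbut-2-en-1-yl)benzene | COCOc1ccc(Br)c(F)c1CC=C(C)C | intermediate
8 | [2-fluoro-4-(methoxymethoxy)-3-(3-methylbut-2-en-1-yl)phenyl]lithium (not isolated) | COCOc1ccc([Li])c(F)c1CC=C(C)C | intermediate
9 | lithium 1-[2-fluoro-4-(methoxymethoxy)-3-(3-methylbut-2-en-1-yl)phenyl]-1-[methoxy(methyl)amino]ethan-1-olate (not isolated) | COCOc1ccc(C(C)(O[Li])N(C)OC)c(F)c1CC=C(C)C | intermediate
10 | 1-[2-fluoro-4-(methoxymethoxy)-3-(3-methylbut-2-en-1-yl)phenyl]ethan-1-one | COCOc1ccc(C(C)=O)c(F)c1CC=C(C)C | intermediate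
11 | lithium 1-[2-fluoro-4-(methoxymethoxy)-3-(3-methylbut-2-en-1-yl)phenyl]ethen-1-olate (not isolated) | COCOc1ccc(C(=C)O[Li])c(F)c1CC=C(C)C | intermediate
12 | ({1-[2-fluoro-4-(methoxymethoxy)-3-(3-methylbut-2-en-1-yl)phenyl]ethenyl}oxy)trimethylsilane | COCOc1ccc(C(=C)O[Si](C)(C)C)c(F)c1CC=C(C)C | intermediate
13 | (3S)-3-[2,2-dimethyl-8-(3-methylbut-2-en-1-yl)chroman-6-yl]-1-[2-fluoro-4-(methoxymethoxy)-3-(3-methylbut-2-en-1-yl)phenyl]-3-[(trimethylsilyl)oxy]propan-1-one (not isolated) | CC(C)=CCc1cc([C@@H](O[Si](C)(C)C)CC(=O)c3ccc(OCOC)c(CC=C(C)C)c3F)cc2c1OC(C)(C)CC2 | intermediate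
14 | (2S)-2-[2,2-dimethyl-8-(3-methylbut-2-en-1-yl)chroman-6-yl]-7-(methoxymethoxy)-8-(3-methylbut-2-en-1-yl)chroman-4-one | CC(C)=CCc1cc([C@@H]2CC(=O)c3ccc(OCOC)c(CC=C(C)C)c3O2)cc2c1OC(C)(C)CC2 | intermediate
15 | (2S)-2-[2,2-dimethyl-8-(3-methylbut-2-en-1-yl)chroman-6-yl]-7-hydroxy-8-(3-methylbut-2-en-1-yl)chroman-4-one | CC(C)=CCc1cc([C@@H]2CC(=O)c3ccc(O)c(CC=C(C)C)c3O2)cc2c1OC(C)(C)CC2 | target

**Step count and risks**

Total step count: 8. Longest linear sequence: 6 steps (steps 3 to 8, from 4); the ring B branch (steps 1 and 2) joins at step 7.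

Steps most likely to fail:

1. Step 7 (Proposed new method). What may go wrong: retro-aldol cleavage and base-induced dehydration of the freed β-alkoxide compete with ring closure, which would erode the enantiomeric purity or stop the fluoride relay; facial control in the aldol stage may also be incomplete with this Lewis-basic substrate. The fallback uses known chemistry, sets out from ketone 10 and aldehyde 3 and comes back at 14. Hydroxide displaces the activated fluoride of 10 (KOH, DMSO–H2O, 80 °C) to give 1-[2-hydroxy-4-(methoxymethoxy)-3-(3-methylbut-2-en-1-yl)phenyl]ethan-1-one F1. Claisen–Schmidt condensation of F1 with 3 (KOH, EtOH, rt) gives the 2′-hydroxychalcone (E)-3-[2,2-dimethyl-8-(3-methylbut-2-en-1-yl)chroman-6-yl]-1-[2-hydroxy-4-(methoxymethoxy)-3-(3-methylbut-2-en-1-yl)phenyl]prop-2-en-1-one F2. Oxa-Michael ring closure (NaOAc, EtOH, reflux) gives the racemic flavanone rac-2-[2,2-dimethyl-8-(3-methylbut-2-en-1-yl)chroman-6-yl]-7-(methoxymethoxy)-8-(3-methylbut-2-en-1-yl)chroman-4-one F3. Preparative chromatography on a chiral stationary phase (amylose tris(3,5-dimethylphenylcarbamate)) then delivers the (S)-enantiomer 14. In this approach O1 comes from ring A and the bond formed is C2–O1, so no aldol β-alkoxide has to be arylated.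

2. Step 4. What may go wrong: loss of LiF from the ortho-fluoroaryllithium (aryne formation) while the slow alkylation is awaited, and allylic transposition or halogen–metal scrambling in the reaction with the prenyl halide. The fallback sets out from aryllithium 6 (made from 5 as in step 4) and comes back at 7. Aryllithium 6 is trapped at −78 °C with allyl bromide, which reacts without warming and offers no regiochemical choice, to give 1-bromo-2-fluoro-4-(methoxymethoxy)-3-(prop-2-en-1-yl)benzene F4. Olefin cross-metathesis of F4 with 2-methylbut-2-ene (second-generation Grubbs catalyst, CH2Cl2, 40 °C) converts allyl into 3-methylbut-2-enyl and gives 7.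

3. Step 5. What may go wrong: proton transfer from the acetyl group of the amide to the aryllithium (protodebromination in place of acylation) and loss of LiF from the ortho-fluoroaryllithium. The fallback avoids organolithium chemistry, sets out from 7 and comes back at 10. Stille coupling of 7 with tributyl(1-ethoxyethenyl)stannane (Pd(PPh3)4, toluene, 100 °C) gives the enol ether 1-(1-ethoxyethenyl)-2-fluoro-4-(methoxymethoxy)-3-(3-methylbut-2-en-1-yl)benzene F5. Brief hydrolysis (1 M HCl, THF, 0 °C) frees ketone 10 while the MOM ether survives.

**Further compounds**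

F1 | step 7 | 1-[2-hydroxy-4-(methoxymethoxy)-3-(3-methylbut-2-en-1-yl)phenyl]ethan-1-one | COCOc1ccc(C(C)=O)c(O)c1CC=C(C)C
F2 | step 7 | (E)-3-[2,2-dimethyl-8-(3-methylbut-2-en-1-yl)chroman-6-yl]-1-[2-hydroxy-4-(methoxymethoxy)-3-(3-methylbut-2-en-1-yl)phenyl]prop-2-en-1-one | CC(C)=CCc1cc(/C=C/C(=O)c3ccc(OCOC)c(CC=C(C)C)c3O)cc2c1OC(C)(C)CC2
F3 | step 7 | rac-2-[2,2-dimethyl-8-(3-methylbut-2-en-1-yl)chroman-6-yl]-7-(methoxymethoxy)-8-(3-methylbut-2-en-1-yl)chroman-4-one | CC(C)=CCc1cc(C2CC(=O)c3ccc(OCOC)c(CC=C(C)C)c3O2)cc2c1OC(C)(C)CC2
F4 | step 4 | 1-bromo-2-fluoro-4-(methoxymethoxy)-3-(prop-2-en-1-yl)benzene | COCOc1ccc(Br)c(F)c1CC=C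
F5 | step 5 | 1-(1-ethoxyethenyl)-2-fluoro-4-(methoxymethoxy)-3-(3-methylbut-2-en-1-yl)benzene | COCOc1ccc(C(=C)OCC)c(F)c1CC=C(C)C
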